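**Plan**
Retrosynthesis: after the simple O-methyl and MOM adjustments, ring C and the oxygen pattern of ring A are undone together. The two neighbouring ring A bonds O1–C8a and C8–O are cut, which gives an open (S)-2,3-diarylpropan-1-ol with Cl on C8a and H on C8.
Enabling feature: ring A carries three contiguous oxygens (C7, C8, C8a), and the chain O1–C2–C3–C4 hangs on C4a beside C8a. A C8≡C8a aryne flanked by the C7 oxygen can therefore take up O1 at C8a and, through the C8 carbanion (Li, then B, then O), the C8 oxygen in one flask.
Further cuts: C3–C4 (enolate benzylation) and the C1'–CH2 bond of the ring B acetic acid.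
Forward order: ring B acid and its imide, ring A benzylic bromide, union at C3–C4, reduction to the alcohol, closure of ring C as the last ring, then 8-O-methylation and release of the 7-OH.
Stereochemistry: the only centre, C3 (S), is set by an Evans alkylation controlled by (S)-4-benzyloxazolidin-2-one and is not touched afterwards.

Key step: step 9

Assumption: isoflavan numbering is used (O1, C2, C3, C4, C4a, C5 to C8, C8a; ring B primed), the centre in the given SMILES is read as 3S, and 1,2,3,4-tetramethoxybenzene, 2-chloro-4-hydroxybenzaldehyde and (S)-4-benzyloxazolidin-2-one are taken as catalogue compounds.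

**Step 1**
Reactants: 1 1,2,3,4-tetramethoxybenzene
Product: 3 2-(2,3,4,5-tetramethoxyphenyl)ethanol, via aryllithium 2 (not isolated)
Conditions: n-BuLi, TMEDA, THF, 0 °C to rt; ethylene oxide (THF solution), −78 °C to rt; H2O quench
Reagents that add atoms: ethylene oxide C1CO1; n-BuLi [Li]CCCC (its lithium is found in 2 only)
Why: Directed ortho-metalation next to a methoxy group (the two free ring positions are equivalent, so only one aryllithium can form) followed by SN2 opening of ethylene oxide installs the two-carbon side chain of ring B.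

**Step 2**
Reactants: 3 2-(2,3,4,5-tetramethoxyphenyl)ethanol
Product: 5 (2,3,4,5-tetramethoxyphenyl)acetic acid, via aldehyde 4 (not isolated)
Conditions: TEMPO (cat.), NaClO2, NaOCl (cat.), MeCN/aq NaH2PO4–Na2HPO4 buffer (pH 6.7), 35 °C
Reagents that add atoms: sodium chlorite [Na+].[O-]Cl=O
Why: TEMPO-catalysed oxidation to aldehyde 4 and Pinnick-type chlorite oxidation in the same buffered medium is a standard way to turn 2-arylethanols with electron-rich rings into arylacetic acids, because only a catalytic amount of hypochlorite is present at any time.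

**Step 3**
Reactants: 5 (2,3,4,5-tetramethoxyphenyl)acetic acid; 6 (S)-4-benzyl-1,3-oxazolidin-2-one
Product: 8 (4S)-4-benzyl-3-[(2,3,4,5-tetramethoxyphenyl)acetyl]-1,3-oxazolidin-2-one, via mixed anhydride 7 (not isolated)
Conditions: PivCl, Et3N, THF, −20 °C; then 6, LiCl, −20 °C to rt
Reagents that add atoms: pivaloyl chloride CC(C)(C)C(=O)Cl (its acyl group is found in 7 only)
Why: N-Acylation of the oxazolidinone through the mixed pivalic anhydride under LiCl/Et3N activation occurs at the less hindered arylacetyl carbonyl and needs no strong base.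

**Step 4**
Reactants: 9 2-chloro-4-hydroxybenzaldehyde
Product: 10 2-chloro-4-(methoxymethoxy)benzaldehyde
Conditions: MOMCl, i-Pr2NEt, CH2Cl2, 0 °C to rt
Reagents that add atoms: chloromethyl methyl ether COCCl
Why: Williamson-type O-alkylation of the acidic phenol gives the MOM acetal, chosen because it withstands organolithiums, later chelates lithium at C8 and leaves under mild acid.

**Step 5**
Reactants: 10 2-chloro-4-(methoxymethoxy)benzaldehyde
Product: 11 [2-chloro-4-(methoxymethoxy)phenyl]methanol
Conditions: NaBH4, MeOH, 0 °C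
Reagents that add atoms: none
Why: Chemoselective hydride reduction of the aldehyde leaves the aryl chloride and the acetal untouched.

**Step 6**
Reactants: 11 [2-chloro-4-(methoxymethoxy)phenyl]methanol
Product: 12 1-(bromomethyl)-2-chloro-4-(methoxymethoxy)benzene
Conditions: CBr4, PPh3, CH2Cl2, 0 °C
Reagents that add atoms: carbon tetrabromide BrC(Br)(Br)Br
Why: The Appel reaction converts the benzylic alcohol into the bromide under neutral conditions that spare the acid-labile MOM group.

**Step 7**
Reactants: 8 (4S)-4-benzyl-3-[(2,3,4,5-tetramethoxyphenyl)acetyl]-1,3-oxazolidin-2-one; 12 1-(bromomethyl)-2-chloro-4-(methoxymethoxy)benzene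
Product: 14 (4S)-4-benzyl-3-[(2S)-3-[2-chloro-4-(methoxymethoxy)phenyl]-2-(2,3,4,5-tetramethoxyphenyl)propanoyl]-1,3-oxazolidin-2-one, via sodium enolate 13 (not isolated)
Conditions: NaN(SiMe3)2, THF, −78 °C; then 12, −78 to −30 °C; AcOH quench at low temperature
Reagents that add atoms: NaN(SiMe3)2 C[Si](C)(C)[N-][Si](C)(C)C.[Na+] (its sodium is found in 13 only)
Why: Evans asymmetric alkylation, in which the chelated Z-enolate 13 is shielded on one face by the C4 benzyl group of the auxiliary, so the benzylic bromide enters from the opposite face and sets the future C3 as S.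

**Step 8**
Reactants: 14 the alkylated imide
Product: 15 (2S)-3-[2-chloro-4-(methoxymethoxy)phenyl]-2-(2,3,4,5-tetramethoxyphenyl)propan-1-ol
Conditions: LiBH4, H2O (1 equiv), Et2O/THF, 0 °C
Reagents that add atoms: none
Why: Reductive removal of the auxiliary with LiBH4 attacks the exocyclic imide carbonyl and runs through to the primary alcohol without enolisation, so the S centre is kept and the auxiliary can be recovered.

**Step 9**
Reactants: 15 (2S)-3-[2-chloro-4-(methoxymethoxy)phenyl]-2-(2,3,4,5-tetramethoxyphenyl)propan-1-ol
Product: 20 (3S)-7-(methoxymethoxy)-3-(2,3,4,5-tetramethoxyphenyl)chroman-8-ol, via dilithio species 16 (not isolated), via aryne 17 (not isolated), via 8-lithiochroman 18 (not isolated), via dimethyl boronate 19 (not isolated)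
Conditions: n-BuLi (2.1 equiv), THF (0.02 M), −78 °C; warm to 0 °C; B(OMe)3, −78 °C to rt; then 30% H2O2, aq NaOH, 0 °C
Reagents that add atoms: n-BuLi [Li]CCCC (lithium of 16, 17 and 18); trimethyl borate COB(OC)OC (boron unit of 19); hydrogen peroxide OO (the C8 oxygen of 20)
Why: Proposed new method: the first n-BuLi makes the lithium alkoxide and the second removes C8–H, the most acidic ring proton because it lies between Cl and the chelating OMOM group; on warming, 16 loses LiCl to give the C8≡C8a aryne 17, the tethered alkoxide adds to C8a and leaves the carbanion on C8 as aryllithium 18, and B(OMe)3 followed by H2O2 converts this through 19 (1,2-shift of the aryl group from boron to oxygen) into the C8 phenol. The closest known reaction types are the anionic benzyne cyclisation of tethered carbanions, lithium amides or thioamides with electrophile quench of the new aryllithium, and the closure of alcohol-tethered benzynes to chromans with uptake of iodine at the neighbouring carbon; new here is an alkoxide as the closing nucleophile followed by borylation and oxidation in the same flask. Ring C closes in the 6-exo-dig mode (O1 onto C8a, C8 outside the new ring), whereas attack at C8 would require an impossibly strained meta-bridged seven-membered ring. Regioselectivity is secured twice, because the inductively withdrawing C7 oxygen distorts the aryne so that C8a is the wider-angled, more electrophilic carbon, and the developing negative charge falls on C8 next to that oxygen, where lithium is chelated by the MOM group. No stereocentre is made, and C3, which is neither acidic nor part of the reacting array, keeps its S configuration. An amine-free base and high dilution are needed so that 18 is not protonated and 16 does not add to the aryne of a second molecule.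

**Step 10**
Reactants: 20 (3S)-7-(methoxymethoxy)-3-(2,3,4,5-tetramethoxyphenyl)chroman-8-ol
Product: 21 (3S)-8-methoxy-7-(methoxymethoxy)-3-(2,3,4,5-tetramethoxyphenyl)chroman
Conditions: MeI, K2CO3, DMF, rt
Reagents that add atoms: iodomethane CI
Why: Williamson methylation of the only free phenol fixes the C8 methoxy group while C7 stays masked, which differentiates the two neighbouring oxygens.

**Step 11**
Reactants: 21 (3S)-8-methoxy-7-(methoxymethoxy)-3-(2,3,4,5-tetramethoxyphenyl)chroman
Product: 22 (3S)-8-methoxy-3-(2,3,4,5-tetramethoxyphenyl)chroman-7-ol, that is (3S)-7-hydroxy-8,2',3',4',5'-pentamethoxyisoflavan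
Conditions: conc. HCl (cat.), MeOH, 45 °C
Reagents that add atoms: none
Why: Acid-catalysed transacetalisation removes the MOM group as dimethoxymethane, while the aryl methyl ethers, the chroman ether and the non-enolisable C3 centre are inert.

**Compound list**
1 | 1,2,3,4-tetramethoxybenzene | COc1ccc(OC)c(OC)c1OC | starting material
2 | 2,3,4,5-tetramethoxyphenyllithium | COc1cc([Li])c(OC)c(OC)c1OC | intermediate
3 | 2-(2,3,4,5-tetramethoxyphenyl)ethanol | COc1cc(CCO)c(OC)c(OC)c1OC | intermediate
4 | (2,3,4,5-tetramethoxyphenyl)acetaldehyde | COc1cc(CC=O)c(OC)c(OC)c1OC | intermediate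
5 | (2,3,4,5-tetramethoxyphenyl)acetic acid | COc1cc(CC(=O)O)c(OC)c(OC)c1OC | intermediate
6 | (S)-4-benzyl-1,3-oxazolidin-2-one | O=C1N[C@@H](Cc2ccccc2)CO1 | starting material
7 | (2,3,4,5-tetramethoxyphenyl)acetic pivalic anhydride | COc1cc(CC(=O)OC(=O)C(C)(C)C)c(OC)c(OC)c1OC | intermediate
8 | (4S)-4-benzyl-3-[(2,3,4,5-tetramethoxyphenyl)acetyl]-1,3-oxazolidin-2-one | COc1cc(CC(=O)N2[C@@H](Cc3ccccc3)COC2=O)c(OC)c(OC)c1OC | intermediate
9 | 2-chloro-4-hydroxybenzaldehyde | O=Cc1ccc(O)cc1Cl | starting material
10 | 2-chloro-4-(methoxymethoxy)benzaldehyde | COCOc1ccc(C=O)c(Cl)c1 | intermediate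
11 | [2-chloro-4-(methoxymethoxy)phenyl]methanol | COCOc1ccc(CO)c(Cl)c1 | intermediate
12 | 1-(bromomethyl)-2-chloro-4-(methoxymethoxy)benzene | COCOc1ccc(CBr)c(Cl)c1 | intermediate
13 | sodium (Z)-enolate of imide 8 | COc1cc(/C=C(\O[Na])N2[C@@H](Cc3ccccc3)COC2=O)c(OC)c(OC)c1OC | intermediate
14 | (4S)-4-benzyl-3-[(2S)-3-[2-chloro-4-(methoxymethoxy)phenyl]-2-(2,3,4,5-tetramethoxyphenyl)propanoyl]-1,3-oxazolidin-2-one | COc1cc([C@H](Cc2ccc(OCOC)cc2Cl)C(=O)N2[C@@H](Cc3ccccc3)COC2=O)c(OC)c(OC)c1OC | intermediate
15 | (2S)-3-[2-chloro-4-(methoxymethoxy)phenyl]-2-(2,3,4,5-tetramethoxyphenyl)propan-1-ol | COc1cc([C@@H](CO)Cc2ccc(OCOC)cc2Cl)c(OC)c(OC)c1OC | intermediate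
16 | lithium alkoxide of 15 lithiated at C8 (between Cl and OMOM) | COc1cc([C@@H](CO[Li])Cc2ccc(OCOC)c([Li])c2Cl)c(OC)c(OC)c1OC | intermediate
17 | C8≡C8a aryne carrying the lithium alkoxide tether | COc1cc([C@@H](CO[Li])CC2=CC=C(OCOC)C#C2)c(OC)c(OC)c1OC | intermediate
18 | (3S)-8-lithio-7-(methoxymethoxy)-3-(2,3,4,5-tetramethoxyphenyl)chroman | COc1cc([C@H]2COc3c(ccc(OCOC)c3[Li])C2)c(OC)c(OC)c1OC | intermediate
19 | dimethyl [(3S)-7-(methoxymethoxy)-3-(2,3,4,5-tetramethoxyphenyl)chroman-8-yl]boronate | COc1cc([C@H]2COc3c(ccc(OCOC)c3B(OC)OC)C2)c(OC)c(OC)c1OC | intermediate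
20 | (3S)-7-(methoxymethoxy)-3-(2,3,4,5-tetramethoxyphenyl)chroman-8-ol | COc1cc([C@H]2COc3c(ccc(OCOC)c3O)C2)c(OC)c(OC)c1OC | intermediate
21 | (3S)-8-methoxy-7-(methoxymethoxy)-3-(2,3,4,5-tetramethoxyphenyl)chroman | COc1cc([C@H]2COc3c(ccc(OCOC)c3OC)C2)c(OC)c(OC)c1OC | intermediate
22 | (3S)-8-methoxy-3-(2,3,4,5-tetramethoxyphenyl)chroman-7-ol | COc1cc([C@H]2COc3c(ccc(O)c3OC)C2)c(OC)c(OC)c1OC | target

Total step count: 11. Longest linear sequence: 8 steps (1, 2, 3, 7, 8, 9, 10, 11).

**Steps most likely to fail**

**Step 9 (bears the label "Proposed new method:").**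
- What may go wrong: capture of the aryne by the aggregated lithium alkoxide may be slower than addition of a second aryllithium to the aryne. The C8 carbanion may also be protonated, or the boronate protodeboronated, before oxidation.
- Fallback (known chemistry): it sets out from 15 and comes back at 20. The aryne is given up and the two events are separated.
- Intramolecular Buchwald–Hartwig-type C–O coupling of the aryl chloride uses Pd(OAc)2, 2-(di-tert-butylphosphino)-1,1'-binaphthyl, Cs2CO3, toluene, 80 °C. The C–Cl bond adds oxidatively to zerovalent palladium. This should give (3S)-7-(methoxymethoxy)-3-(2,3,4,5-tetramethoxyphenyl)chroman F1.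
- The C8–H of F1 now lies between O1 and the MOM ether. Directed ortho-metalation (n-BuLi, THF, 0 °C) removes it to give 18, which is borylated and oxidised as above to 20.

**Step 7.**
- What may go wrong: the hindered ortho-substituted arylacetyl enolate may convert slowly, the acidic alpha-aryl centre may epimerise by proton exchange, or the labile benzylic bromide may decompose.
- Fallback: it sets out from 5 and 10 and comes back at 15. The auxiliary is replaced by catalytic asymmetric hydrogenation.
- Perkin condensation (Ac2O, Et3N, 110 °C) should give (E)-3-[2-chloro-4-(methoxymethoxy)phenyl]-2-(2,3,4,5-tetramethoxyphenyl)prop-2-enoic acid F2.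
- Hydrogenation uses [Rh(cod)2]BF4 and a chiral ferrocene-based diphosphine (H2, MeOH), with the ligand enantiomer chosen for the S product. It should give (2S)-3-[2-chloro-4-(methoxymethoxy)phenyl]-2-(2,3,4,5-tetramethoxyphenyl)propanoic acid F3.
- BH3·THF reduces F3 to 15.

**Step 2.**
- What may go wrong: hypochlorite may chlorinate the very electron-rich ring B, or over-oxidation may occur at the benzylic carbon through the enolisable aldehyde.
- Fallback: it sets out from 1 and comes back at 5. The side chain is brought in at the acid oxidation level.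
- Bromination (NBS, MeCN, 0 °C) should give 1-bromo-2,3,4,5-tetramethoxybenzene F4.
- Negishi-type alpha-arylation with the Reformatsky reagent BrZnCH2CO2t-Bu (Pd(dba)2, P(t-Bu)3, THF, rt) should give tert-butyl (2,3,4,5-tetramethoxyphenyl)acetate F5.
- CF3CO2H in CH2Cl2 cleaves F5 to 5.

**Further compounds**
F1 | step 9 | (3S)-7-(methoxymethoxy)-3-(2,3,4,5-tetramethoxyphenyl)chroman | COc1cc([C@H]2COc3cc(OCOC)ccc3C2)c(OC)c(OC)c1OC
F2 | step 7 | (E)-3-[2-chloro-4-(methoxymethoxy)phenyl]-2-(2,3,4,5-tetramethoxyphenyl)prop-2-enoic acid | COCOc1ccc(/C=C(/C(=O)O)c2cc(OC)c(OC)c(OC)c2OC)c(Cl)c1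
F3 | step 7 | (2S)-3-[2-chloro-4-(methoxymethoxy)phenyl]-2-(2,3,4,5-tetramethoxyphenyl)propanoic acid | COc1cc([C@H](Cc2ccc(OCOC)cc2Cl)C(=O)O)c(OC)c(OC)c1OC
F4 | step 2 | 1-bromo-2,3,4,5-tetramethoxybenzene | COc1cc(Br)c(OC)c(OC)c1OC
F5 | step 2 | tert-butyl (2,3,4,5-tetramethoxyphenyl)acetate | COc1cc(CC(=O)OC(C)(C)C)c(OC)c(OC)c1OC
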